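## Retrosynthetic overview

1. Target 20 ⇒ cis-fused keto alcohol 18 + umbelliferone 19. The C11–O bond is made last, by a Mitsunobu reaction.
2. The decalin of 17/18 ⇒ bicyclo[3.1.0]hexan-2-one 15 with the open C6–C11 chain on C5: disconnect C9–C10 (ring B) and reconnect C2–C10. In the forward sense ring B closes while the five-membered ring C2–C3–C4–C5–C10 takes in the cyclopropane CH2 (C1) and becomes six-membered ring A.
3. Enabling feature: in ring A the C3 ketone and the quaternary ring-fusion carbon C10 are 1,4-related through C2 and C1. C10 is therefore the homo-Michael position of C3=O, and a C2–C10 bond turns ring A into an acylcyclopropane with a tertiary, cation-stabilising carbon. The C7=C8 alkene of ring B lies where the cation left by attack of C9 on C10 loses a proton.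
4. 15 ⇒ (R)-4-alkyl-3-methylcyclopentenone 10 (1,2-reduction, OH-directed cyclopropanation, oxidation, gem-dimethylation) ⇒ enynyl pivalate 8 (Rautenstrauch rearrangement with chirality transfer) ⇒ geraniol 1 + trimethylsilylacetylene 5 (catalytic asymmetric alkynylation).
5. Order of ring formation: cyclopentenone ring (step 5), cyclopropane (step 7), then ring B closure together with the five-to-six enlargement to ring A (step 10). The coumarin is brought in ready-made.

Key step: step 10

Remark on the chemistry: drimane numbering is used. Ring A is C1–C5 and C10, with C3 the ketone, C4 the CMe2 carbon, C5 the ring-fusion CH and C10 the ring-fusion C–CH3. Ring B is C5–C10, with C7=C8, a methyl on C8 and C11H2OAr on C9. Read from the SMILES, the decalin is cis-fused: H-5, CH3-10 and H-9 lie on one face and C11 on the other, (5S,9R,10S). The route is planned for this isomer.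

## Route

Step 1
Reactants: 1 geraniol
Product: 2 geranyl tert-butyldiphenylsilyl (TBDPS) ether
Conditions: TBDPSCl, imidazole, CH2Cl2, 0 °C to rt
Reagents that add atoms: tert-butyl(chloro)diphenylsilane, CC(C)(C)[Si](Cl)(c1ccccc1)c1ccccc1
Why: Standard silylation of a primary alcohol gives a bulky, weakly Lewis-basic ether that should survive bases, zinc reagents, gold catalysis and the Lewis acid of step 10, and no stereocenter is involved.

Step 2
Reactants: 2 geranyl TBDPS ether
Product: 4 (2E,6E)-8-(TBDPS-oxy)-2,6-dimethylocta-2,6-dienal, via allylic alcohol 3 (not isolated)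
Conditions: SeO2 (0.1 equiv), t-BuOOH, salicylic acid (0.1 equiv), CH2Cl2, 0 °C to rt; wash; crude, MnO2, CH2Cl2, rt
Reagents that add atoms: tert-butyl hydroperoxide, CC(C)(C)OO (oxygen, relayed by selenium dioxide, O=[Se]=O)
Why: The Riley oxidation (ene reaction, then 2,3-sigmatropic shift) attacks the E-methyl group of the more electron-rich terminal trisubstituted alkene, and MnO2 oxidation of the crude material converges alcohol and aldehyde on the E-enal.

Step 3
Reactants: 4 enal; 5 trimethylsilylacetylene
Product: 7 (3R,4E,8E)-10-(TBDPS-oxy)-4,8-dimethyldeca-4,8-dien-1-yn-3-ol, via silylalkynol 6 (not isolated)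
Conditions: Me2Zn, (R,R)-ProPhenol (10 mol %), Ph3P=O (20 mol %), toluene, 0 °C; aq NH4Cl; crude, K2CO3 (0.2 equiv), MeOH, rt
Reagents that add atoms: none
Why: Catalytic asymmetric alkynylation of an enal by the dinuclear zinc–ProPhenol alkynylide should set the carbinol centre by ligand-controlled Re-face addition, and methanolysis then removes only the alkynyl silane.

Step 4
Reactants: 7 propargylic alcohol
Product: 8 (3R,4E,8E)-10-(TBDPS-oxy)-4,8-dimethyldeca-4,8-dien-1-yn-3-yl pivalate
Conditions: pivaloyl chloride, Et3N, 4-(dimethylamino)pyridine (cat.), CH2Cl2, 0 °C to rt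
Reagents that add atoms: pivaloyl chloride, CC(C)(C)C(=O)Cl
Why: Acylation of the secondary alcohol with retention installs the migrating ester needed for the Rautenstrauch rearrangement.

Step 5
Reactants: 8 enynyl pivalate
Product: 10 (R)-4-[(E)-5-(TBDPS-oxy)-3-methylpent-3-enyl]-3-methylcyclopent-2-en-1-one, via dienyl pivalate 9 (not isolated)
Conditions: Ph3PAuCl (5 mol %), AgSbF6 (5 mol %), wet MeCN, −20 °C
Reagents that add atoms: none
Why: In the Rautenstrauch rearrangement catalysed by cationic monovalent gold, the 1,2-acyloxy shift and the ring closure of the helical pentadienyl cation anti to the departing C–O bond should transfer the carbinol configuration to the ring carbon bearing the chain (future C5), and water cleaves 9 to the conjugated enone.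

Step 6
Reactants: 10 cyclopentenone
Product: 11 (1S,4R)-cis-4-[(E)-5-(TBDPS-oxy)-3-methylpent-3-enyl]-3-methylcyclopent-2-en-1-ol
Conditions: NaBH4, CeCl3·7H2O, MeOH, −78 °C
Reagents that add atoms: none
Why: Luche 1,2-reduction delivers hydride to the ring face opposite the C4 side chain, which should give the cis-1,4 alcohol with OH and chain on the same face.

Step 7
Reactants: 11 cis-cyclopentenol
Product: 12 (1R,2S,4R,5R)-4-[(E)-5-(TBDPS-oxy)-3-methylpent-3-enyl]-5-methylbicyclo[3.1.0]hexan-2-ol (OH, side chain and cyclopropane CH2 all on one face)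
Conditions: Et2Zn, CH2I2, CH2Cl2, −20 to 0 °C
Reagents that add atoms: diiodomethane, ICI
Why: In the hydroxyl-directed Simmons–Smith cyclopropanation (Furukawa reagent) the zinc alkoxide delivers CH2 to the face that carries OH and therefore the chain, which sets both bridgeheads (future C2 and C10), and the alkoxide acceleration should spare the remote alkene.

Step 8
Reactants: 12 cyclopropyl carbinol
Product: 13 (1R,4R,5R)-4-[(E)-5-(TBDPS-oxy)-3-methylpent-3-enyl]-5-methylbicyclo[3.1.0]hexan-2-one
Conditions: Dess–Martin periodinane, CH2Cl2, 0 °C to rt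
Reagents that add atoms: none
Why: Dess–Martin oxidation turns the directing alcohol into the activating ketone under near-neutral conditions that leave cyclopropane, alkene and silyl ether untouched.

Step 9
Reactants: 13 bicyclic ketone
Product: 15 (1R,4S,5R)-4-[(E)-5-(TBDPS-oxy)-3-methylpent-3-enyl]-3,3,5-trimethylbicyclo[3.1.0]hexan-2-one, via monomethyl ketone 14 (not isolated)
Conditions: KN(SiMe3)2 (1.2 equiv), MeI, THF, −78 to 0 °C; second charge KN(SiMe3)2 (1.5 equiv), MeI, −78 °C to rt
Reagents that add atoms: iodomethane, CI
Why: Exhaustive enolate methylation is regioselective because enolisation towards the cyclopropane bridgehead is blocked by strain, so both methyl groups go onto the CH2 flank (future C4), which ends up non-stereogenic.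

Step 10
Reactants: 15 trimethylbicyclo[3.1.0]hexan-2-one
Product: 17 (5S,9R,10S)-11-(TBDPS-oxy)drim-7-en-3-one (cis-fused decalone), via tin enolate 16 (not isolated)
Conditions: SnCl4 (1.5 equiv), CH2Cl2 (0.01 M), −78 to −30 °C; aq NaHCO3
Reagents that add atoms: none
Why: Proposed new method: SnCl4 binds the C3 ketone of 15 and the strained zero-atom bridge C2–C10 breaks as the C8=C9 alkene attacks C10 from the rear, so the cyclopentanone ring C2–C3–C4–C5–C10 takes up the cyclopropane CH2 (C1) and becomes six-membered ring A as tin enolate 16, after which the C8 cation loses H-7 to give the C7=C8 alkene and 16 is protonated at C2. The closest known reaction types are olefin participation in the Lewis-acid opening of acylcyclopropanes (stereospecific, with inversion at the attacked carbon) and the acid-induced thujane-to-p-menthane ring enlargement, in which a bicyclo[3.1.0]hexane breaks its internal bond because only that path gives a tertiary cation, and what is new is their combination in one substrate. Ring B closes 6-exo-tet at C10 (the breaking C10–C2 bond lies outside the new ring) and 6-endo-trig at the alkene through a chair, whereas ring A is not closed but enlarged from five to six atoms. C10 is set by inversion, since the chain and the cyclopropane CH2 sit on the same face of 15 and rear-side entry of C9 leaves CH3-10 cis to H-5 (a free C10 cation should give the same cis fusion because A1,2 strain with CH3-10 and the gem-dimethyl group hold the C5 chain axial), and C9 is set by the E alkene geometry, which places C11 equatorial on the ring B chair and hence trans to CH3-10. The step needs bond selectivity (C2–C10 over C2–C1), secured by tertiary versus primary charge and by six- versus seven-membered closure, survival of the allylic C11–O bond, secured by the bulky weakly basic silyl ether and low temperature, and proton loss towards C7, which follows the preference of acid cyclisations of farnesyl derivatives to drim-7-enes. Collapse of enolate carbon C2 onto C8 (formal 3+2 addition) is disfavoured because C9 is equatorial on ring A, which holds C2 anti to C9 and far from C8.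

Step 11
Reactants: 17 silyl ether
Product: 18 (5S,9R,10S)-11-hydroxydrim-7-en-3-one
Conditions: Bu4NF, THF, 0 °C to rt
Reagents that add atoms: none
Why: Fluoride-induced desilylation frees the primary alcohol, and no stereocenter is at risk because C5, C9 and C10 are not alpha to the ketone.

Step 12
Reactants: 18 keto alcohol; 19 umbelliferone (7-hydroxycoumarin)
Product: 20 target, 7-{[(1R,4aS,8aS)-2,5,5,8a-tetramethyl-6-oxo-1,4,4a,5,6,7,8,8a-octahydronaphthalen-1-yl]methoxy}-2H-chromen-2-one
Conditions: PPh3, diisopropyl azodicarboxylate, THF, 0 °C to rt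
Reagents that add atoms: none
Why: Mitsunobu etherification of a primary alcohol with an acidic phenol forms the C11–O bond under neutral conditions that should tolerate ketone, alkene and lactone, and it touches no stereocenter.

## Compound list

1 | geraniol | CC(C)=CCC/C(C)=C/CO | starting material
2 | geranyl TBDPS ether | CC(C)=CCC/C(C)=C/CO[Si](c1ccccc1)(c1ccccc1)C(C)(C)C | intermediate
3 | (2E,6E)-8-(TBDPS-oxy)-2,6-dimethylocta-2,6-dien-1-ol | OC/C(C)=C/CC/C(C)=C/CO[Si](c1ccccc1)(c1ccccc1)C(C)(C)C | intermediate
4 | (2E,6E)-8-(TBDPS-oxy)-2,6-dimethylocta-2,6-dienal | O=C/C(C)=C/CC/C(C)=C/CO[Si](c1ccccc1)(c1ccccc1)C(C)(C)C | intermediate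
5 | trimethylsilylacetylene | C#C[Si](C)(C)C | starting material
6 | (3S,4E,8E)-10-(TBDPS-oxy)-4,8-dimethyl-1-(trimethylsilyl)deca-4,8-dien-1-yn-3-ol | C[Si](C)(C)C#C[C@@H](O)/C(C)=C/CC/C(C)=C/CO[Si](c1ccccc1)(c1ccccc1)C(C)(C)C | intermediate
7 | (3R,4E,8E)-10-(TBDPS-oxy)-4,8-dimethyldeca-4,8-dien-1-yn-3-ol | C#C[C@@H](O)/C(C)=C/CC/C(C)=C/CO[Si](c1ccccc1)(c1ccccc1)C(C)(C)C | intermediate
8 | pivalate of 7 | C#C[C@@H](OC(=O)C(C)(C)C)/C(C)=C/CC/C(C)=C/CO[Si](c1ccccc1)(c1ccccc1)C(C)(C)C | intermediate
9 | 4-alkyl-3-methylcyclopenta-1,3-dienyl pivalate type dienol ester (ring carbon with the chain as in 10) | CC1=CC(OC(=O)C(C)(C)C)=C[C@H]1CC/C(C)=C/CO[Si](c1ccccc1)(c1ccccc1)C(C)(C)C | intermediate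
10 | (R)-4-[(E)-5-(TBDPS-oxy)-3-methylpent-3-enyl]-3-methylcyclopent-2-en-1-one | CC1=CC(=O)C[C@H]1CC/C(C)=C/CO[Si](c1ccccc1)(c1ccccc1)C(C)(C)C | intermediate
11 | (1S,4R)-cis-cyclopentenol | CC1=C[C@@H](O)C[C@H]1CC/C(C)=C/CO[Si](c1ccccc1)(c1ccccc1)C(C)(C)C | intermediate
12 | (1R,2S,4R,5R)-5-methylbicyclo[3.1.0]hexan-2-ol with OH, chain and cyclopropane CH2 cis | O[C@H]1C[C@@H](CC/C(C)=C/CO[Si](c2ccccc2)(c2ccccc2)C(C)(C)C)[C@@]2(C)C[C@@H]12 | intermediate
13 | (1R,4R,5R)-5-methylbicyclo[3.1.0]hexan-2-one, chain cis to cyclopropane CH2 | O=C1C[C@@H](CC/C(C)=C/CO[Si](c2ccccc2)(c2ccccc2)C(C)(C)C)[C@@]2(C)C[C@@H]12 | intermediate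
14 | (1R,3R,4R,5R)-3,5-dimethyl ketone (3-methyl trans to the chain) | O=C1[C@H](C)[C@@H](CC/C(C)=C/CO[Si](c2ccccc2)(c2ccccc2)C(C)(C)C)[C@@]2(C)C[C@@H]12 | intermediate
15 | (1R,4S,5R)-3,3,5-trimethylbicyclo[3.1.0]hexan-2-one, chain cis to cyclopropane CH2 | O=C1C(C)(C)[C@@H](CC/C(C)=C/CO[Si](c2ccccc2)(c2ccccc2)C(C)(C)C)[C@@]2(C)C[C@@H]12 | intermediate
16 | trichlorotin enolate (C2=C3) of 17 | CC1=CC[C@@H]2C(C)(C)C(O[Sn](Cl)(Cl)Cl)=CC[C@]2(C)[C@@H]1CO[Si](c1ccccc1)(c1ccccc1)C(C)(C)C | intermediate
17 | (5S,9R,10S)-11-(TBDPS-oxy)drim-7-en-3-one, cis-fused | CC1=CC[C@@H]2C(C)(C)C(=O)CC[C@]2(C)[C@@H]1CO[Si](c1ccccc1)(c1ccccc1)C(C)(C)C | intermediate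
18 | (5S,9R,10S)-11-hydroxydrim-7-en-3-one | CC1=CC[C@@H]2C(C)(C)C(=O)CC[C@]2(C)[C@@H]1CO | intermediate
19 | umbelliferone | Oc1ccc2ccc(=O)oc2c1 | starting material
20 | target | CC1=CC[C@@H]2C(C)(C)C(=O)CC[C@]2(C)[C@@H]1COc1ccc2ccc(=O)oc2c1 | target

## Step count and risks

Total step count: 12. Longest linear sequence: 12 steps (1 to 20).

**1. Step 10 (key step).**
- What may go wrong: the C10 cation may lose a proton before the alkene arrives, and loss towards C5 would erase the only controlling stereocenter. The external cyclopropane bond may be opened by chloride. The allylic silyl ether may ionise. The final proton loss may be unselective.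
- Fallback with known chemistry, from 10 back to 17; it keeps the five-to-six enlargement of ring A. Two kinetic alpha'-methylations of 10 (LiN(iPr)2, MeI, THF, −78 °C) should give the monomethyl enone F1 and then the gem-dimethyl enone F2.
- Lewis-acid-induced conjugate addition of the tethered trisubstituted alkene to the enone (MeAlCl2, CH2Cl2, −78 to 0 °C) comes next. Attack on the beta carbon from the face of the tether, followed by proton loss, should give the cis-hydrindanone F3.
- One-carbon homologation of the cyclopentanone with Me3SiCHN2/BF3·OEt2 (Tiffeneau–Demjanov type) follows. The CH2 flank migrates rather than the quaternary one, which should give the alpha-silyl ketone F4. Acidic work-up protodesilylates F4 to 17.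

**2. Step 5.**
- What may go wrong: the helical pentadienyl cation may invert before ring closure, which would erode the chirality transfer.
- Fallback, from 10 back to 11: the stereochemical burden is moved to a reagent-controlled reduction. Scalemic 10 is reduced with catecholborane and (R)-tetrahydro-1-methyl-3,3-diphenyl-1H,3H-pyrrolo[1,2-c][1,3,2]oxazaborole (Corey–Bakshi–Shibata reduction, toluene, −78 °C) in place of the Luche reduction.
- Both enantiomers should then receive the (1S) carbinol. The wanted (R)-enone gives cis alcohol 11, and the minor (S)-enone gives the trans-cyclopentenol F5. F5 is a diastereomer that can be removed by chromatography before step 7.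

**3. Step 12.**
- What may go wrong: substitution at the beta-branched C11 may be slow, and the alkoxyphosphonium salt may instead eliminate towards the allylic H-9.
- Fallback, from 18 back to 20: the other C–O bond is made instead. This is a Pd-catalysed aryl–oxygen cross-coupling of the primary alcohol 18 with commercial 7-bromocoumarin (Pd2(dba)3, tBuBrettPhos, Cs2CO3, toluene, 90 °C). It needs no substitution at C11 and makes no new intermediate.

## Further compounds

F1 | step 10 | (4R,5R)-4-[(E)-5-(TBDPS-oxy)-3-methylpent-3-enyl]-3,5-dimethylcyclopent-2-en-1-one | CC1=CC(=O)[C@H](C)[C@H]1CC/C(C)=C/CO[Si](c1ccccc1)(c1ccccc1)C(C)(C)C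
F2 | step 10 | (S)-4-[(E)-5-(TBDPS-oxy)-3-methylpent-3-enyl]-3,5,5-trimethylcyclopent-2-en-1-one | CC1=CC(=O)C(C)(C)[C@H]1CC/C(C)=C/CO[Si](c1ccccc1)(c1ccccc1)C(C)(C)C
F3 | step 10 | cis-hydrindanone (ring A still five-membered, ketone between CMe2 and CH2; C5, C9, C10 as in 17) | CC1=CC[C@@H]2C(C)(C)C(=O)C[C@]2(C)[C@@H]1CO[Si](c1ccccc1)(c1ccccc1)C(C)(C)C
F4 | step 10 | 2-trimethylsilyl derivative of 17 (C2 epimers, centre erased on desilylation) | CC1=CC[C@@H]2C(C)(C)C(=O)C([Si](C)(C)C)C[C@]2(C)[C@@H]1CO[Si](c1ccccc1)(c1ccccc1)C(C)(C)C
F5 | step 5 | (1S,4S)-trans-4-[(E)-5-(TBDPS-oxy)-3-methylpent-3-enyl]-3-methylcyclopent-2-en-1-ol | CC1=C[C@@H](O)C[C@@H]1CC/C(C)=C/CO[Si](c1ccccc1)(c1ccccc1)C(C)(C)C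
F0 | step 12 | none | none
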